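Amounts are what you want from this flask, so here is what was charged, what was read and what is asked.

| setting | Wednesday's | flask |
|---|---|---|
| substrate | 20 mM | 20 mM |
| coupling partner | 2.4 equiv | 1.20 equiv |
| remark | run made earlier |  |
| time |  | 5.0 h |

- Wednesday's (time / min: substrate / %, single product / %, other mono adduct / %): 5.00: 95.6, 0.8, 3.9; 10.0: 92.9, 1.2, 5.4; 15.0: 87.7, 3.5, 6.0; 30.0: 77.1, 6.7, 12.6; 60.0: 65.7, 11.6, 20.2

(scatter of a reading: 1 percentage point)



- amount of substrate at 5.0 h, in percent of the substrate charged
- amount of single product at 5.0 h, in percent of the substrate charged
- amount of other mono adduct at 5.0 h, in percent of the substrate charged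
- amount of bis adduct at 5.0 h, in percent of the substrate charged

One number carries the argument: the selectivity factor S, the ratio of other mono adduct to single product as the two first form, read at 60.0 min as 1.74, a reading with the scatter of its two values. Equal sites would give S = 1, the statistical zero of the scale.

Build the flask up by steps, as my own reckoning. Take the first addition with coupling partner held at its charge (pseudo-first-order), and scale the logarithm of Wednesday's substrate by time and partner: 35.0% remains. Now let the partner be consumed, which I estimate as an average of 0.7 of its charge, and my figure for substrate rises to 47.9%.

Next add the second addition, taking the two sites as independent. Let u be the surviving fraction of the site that gives single product; the other site survives as v = u^S, and uv is the substrate left. So u = 0.765 and v = 0.627. Single product, (1−u)v, comes to 14.7%, other mono adduct, u(1−v), to 28.5%, and bis adduct, (1−u)(1−v), to 8.77%. In this reckoning single product still carries the quicker site, so the ratio of other mono adduct to single product comes out higher than S, at 1.94.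

For the rest, Wednesday's last readings leave a gap of 2.5 percentage points, too noisy to price anything further.

The forecast says 44% substrate, 15% single product, 30% other mono adduct and 11% bis adduct, which is less substrate than mine. Of the bis adduct it says: “That fits two roughly independent sites, with the second addition at about the same rate as the corresponding first.”

The flask gives 45.4%, 9.94%, 29.4% and 11.8%, in that order.

    substrate + coupling partner → single product (k = 0.0576 L mol⁻¹ min⁻¹)
    substrate + coupling partner → other mono adduct (k = 0.106 L mol⁻¹ min⁻¹)
    coupling partner + single product → bis adduct (k = 0.167 L mol⁻¹ min⁻¹)
    coupling partner + other mono adduct → bis adduct (k = 0.0691 L mol⁻¹ min⁻¹)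
    2 substrate → homo dimer (k = 6.42 × 10⁻⁵ L mol⁻¹ min⁻¹)
    single product ⇌ isomer of the product (K = 1.20, k = 0.00170 min⁻¹)

Put this flask's substrate into the rule with S: it gives 29.6% other mono adduct against 29.4%, but 15.2% single product against 9.94%, and in this flask at 5.00 h, each step taken net, other mono adduct is made 2.37 times as fast as it is used up, single product 0.939 times. In the neighbour flask with 2.00 equiv of coupling partner and 25.7% substrate, the rule gives 35.2% other mono adduct against 34.4%, and 16.5% single product against 9.75%.

Readings and results stem from a simulated flask with made-up constants; scatter was added.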